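Remark on conventions and one assumption: ring A is the benzoyl ring (C1 bears the ester carbonyl) and ring B is the salicylic acid ring (primed numbers, C1' bears the carboxyl group). The target has no stereogenic element, so alkene 2 is assumed to be usable as a mixture of geometric isomers because it is hydrogenated in the next step.

## Analysis of the target

Compound 14 is a depside, 4-[(2,4-dimethoxy-6-propylbenzoyl)oxy]-2-hydroxy-6-pentylbenzoic acid. Its two benzene rings are not fused and are joined only by an aryl ester between the C1 carbonyl of ring A and O4' of ring B. Ring A carries methoxy groups at C2 and C4 and a propyl group at C6. Ring B is a salicylic acid with CO2H at C1', OH at C2', the ester oxygen at C4' and a pentyl chain at C6'. There is no stereocenter, so the problem is one of regiochemistry and functional-group tolerance. The sensitive groups are the depside ester (a phenyl ester, open to hydroxide, alkoxide and amines, though shielded by the two ortho substituents of ring A) and the ring B acid, an oxygen-rich ortho-hydroxybenzoic acid that loses CO2 on heating or in strong acid. The difficulties are acyl transfer from a di-ortho-substituted benzoic acid, telling apart the two oxygens of ring B, and placing carbon substituents at both C1' and C6'. The strategy rests on one feature: the C1' carboxyl is flanked by the oxygenated C2' and by C6', whereas the ring A carbonyl is flanked by C2–OMe and C6–propyl. If C6' carries hydrogen, that C6'–H is the only C–H ortho to a carboxylate in the whole molecule, so a carboxylate-bound metal can reach only that position.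

## Retrosynthetic reasoning

14 to 13. The last bond cut is the O2'–benzyl bond. The 2'-phenol must be masked during the metal-mediated step, because a free salicylate would chelate the metal through both oxygens and is open to oxidation. A benzyl ether is chosen because neutral hydrogenolysis at room temperature leaves the depside ester, the methyl ethers and the decarboxylation-prone acid untouched.

13 to 11 and 12. The C6'–pentyl bond is cut. It is cut there because the carboxylate of 11 can direct a metal only to C6'–H, so no blocking group or prior halogenation is needed. The gain is that ring B no longer has to be bought or built with its alkyl chain, and the chain is introduced last on an otherwise complete depside. The forward reaction must deliver a primary alkyl group with β-hydrogens from 12 to the palladated carbon, and must give reductive elimination faster than β-hydride elimination. It must also spare the ester and the acid.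

11 to 10. The carboxyl group is traced back to an aldehyde. The aldehyde is a masked acid that needs no protecting group, and its hydrogen bond to the neighbouring hydroxyl is what separates the two phenols in the earlier steps. A Pinnick oxidation unmasks it without touching the ester or the benzyl ether.

10 to 9. The O2'–benzyl bond is cut. Benzylation is placed after ester formation so that the only free hydroxyl left in 9 is the one to be protected.

9 to 6 and 7 (through 8). The acyl C–O4' bond of the depside is cut. Compound 7 is cheap, and its 4-hydroxyl is the more acidic and more nucleophilic one because the 2-hydroxyl is tied up in a hydrogen bond to the formyl group. The hindered acid 6 is activated as its chloride 8 to force the acylation.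

6 to 5 to 3. The C1–carboxyl bond is traced back through the aldehyde 5 to a C–H bond of 3. The two methoxy groups of 3 direct an electrophilic formylation to the carbon ortho to one and para to the other, which is the carbon next to the propyl chain. That gives exactly the 2,4-dimethoxy-6-propyl pattern.

3 to 2 to 1. The propyl chain is cut at its first C–C bond. A Wittig ethylidenation of 1 followed by hydrogenation of 2 installs a saturated three-carbon chain without any cross-coupling of an alkyl metal.

## Alternatives that were turned down

Alternative 1: The disconnection is the C1–C6 bond of ring A. Ring A is unfolded into a linear chain that is already attached to O4' of a protected ring B, namely 3-(benzyloxy)-4-[(benzyloxy)carbonyl]-5-pentylphenyl 3,5,7-trioxodecanoate A2. In the forward key step a mild amine base and then acid make the C2 methylene add to the C7 ketone. Dehydration and enolisation then give benzyl 2-(benzyloxy)-4-[(2,4-dihydroxy-6-propylbenzoyl)oxy]-6-pentylbenzoate A1.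
- For: it follows polyketide logic, and the ester is made from an unhindered acyl chain before ring A exists. On the acyl-transfer problem it is stronger than the chosen route, which must push a di-ortho-substituted acid chloride onto a phenol.
- Against: A2 is a phenyl ester of a polyketo acid. Its phenoxide is a good leaving group, so lactonisation of the C5 enol oxygen onto C1 and Claisen-type C-acylation, both with loss of ring B, compete with the aldol. A2 is itself hard to assemble. After A1 both ring A phenols must be methylated, the chelated one reluctantly, before a double hydrogenolysis. Ring B must also already carry the pentyl chain.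
- Comparison: more steps and a fragile key substrate. The chosen route keeps stable aromatic intermediates throughout and puts its risk into one well-defined C–C coupling.

Alternative 2: The disconnection is the O4'–C4' aryl–oxygen bond rather than the acyl–oxygen bond. In the forward key step a divalent copper salt promotes an oxidative Chan–Lam coupling of the carboxylate oxygen of acid 6 with [4-(tert-butoxycarbonyl)-3-(methoxymethoxy)-5-pentylphenyl]boronic acid A4. The product is tert-butyl 4-[(2,4-dimethoxy-6-propylbenzoyl)oxy]-2-(methoxymethoxy)-6-pentylbenzoate A3.
- For: the nucleophile is the carboxylate oxygen, so the shielding of the ring A carbonyl carbon does not matter. On this point it is stronger than the chosen route. It also shares acid 6.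
- Against: A4 needs boron at C4' of a ring that already holds the pentyl chain, a protected phenol and an ester, which means several steps including a regioselective borylation. O-arylation of a hindered, weakly nucleophilic carboxylate must also outrun protodeboronation, oxidative hydroxylation and homocoupling of A4. Two acid-labile groups must then be removed from a product that decarboxylates readily.
- Comparison: it spends a delicate step on the ester bond, which ordinary acylation forms in step 5, and it does not shorten the construction of ring B. The chosen route uses its one demanding step to save that construction.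

Alternative 3: The disconnection cuts both the C1–carbonyl and the carbonyl–O4' bonds, with the carbonyl carbon coming from carbon monoxide A8. The other two components are 2-iodo-1,5-dimethoxy-3-propylbenzene A6 (one iodination of 3) and benzyl 2,4-dihydroxy-6-pentylbenzoate A7. In the forward key step a palladium catalyst with a wide-bite-angle bisphosphine and an amine base takes A6 through oxidative addition to zerovalent palladium and insertion of A8. The 4-hydroxyl of A7 then captures the acylpalladium to give benzyl 4-[(2,4-dimethoxy-6-propylbenzoyl)oxy]-2-hydroxy-6-pentylbenzoate A5.
- For: it is highly convergent and skips the formylation, oxidation and acid chloride steps on ring A. The chelated 2'-hydroxyl needs no protection and one hydrogenolysis finishes the synthesis. In convergence and in the mildness of its last bond-forming step it is at least as strong as the chosen route.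
- Against: oxidative addition into an electron-rich, di-ortho-substituted aryl iodide is slow. The acylpalladium must be intercepted by a phenol, a poorer nucleophile than an aliphatic alcohol, so reduction of the iodide and direct O-arylation can compete. A7, with the pentyl chain in place, has to come from a separate synthesis.
- Comparison: the chosen strategy builds ring B from the cheap aldehyde 7 and adds the pentyl chain last, so the chain can be varied from the common acid 11. The price is a hotter, oxidative metal step on the finished depside.

Key step: step 8

## Route

Step 1
Reactants: 1 3,5-dimethoxybenzaldehyde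
Product: 2 1,3-dimethoxy-5-(prop-1-en-1-yl)benzene (mixture of Z and E isomers)
Conditions: EtPPh3Br, KOtBu, THF, 0 °C to rt
Reagents that add atoms: ethyltriphenylphosphonium bromide, CC[P+](c1ccccc1)(c1ccccc1)c1ccccc1.[Br-]
Why: Wittig olefination of an unhindered aromatic aldehyde with a non-stabilised ylide; the geometry of the alkene is irrelevant because it is hydrogenated in step 2.

Step 2
Reactants: 2 1,3-dimethoxy-5-(prop-1-en-1-yl)benzene
Product: 3 1,3-dimethoxy-5-propylbenzene
Conditions: H2 (1 atm), 10% Pd/C, EtOAc, rt
Reagents that add atoms: none
Why: Catalytic hydrogenation of a styrene-type double bond; the aryl methyl ethers and the ring are inert under these conditions.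

Step 3
Reactants: 3 1,3-dimethoxy-5-propylbenzene
Product: 5 2,4-dimethoxy-6-propylbenzaldehyde, via aryliminium chloride 4 (not isolated)
Conditions: POCl3, DMF, 0 °C to 70 °C; then ice, aq. NaOH to pH 7
Reagents that add atoms: N,N-dimethylformamide, CN(C)C=O; water, O
Why: Vilsmeier–Haack formylation; the chloroiminium electrophile should attack the carbon that is ortho to one methoxy group and para to the other, next to the propyl chain, because the position between the two methoxy groups is more crowded, and hydrolysis of 4 releases the aldehyde.

Step 4
Reactants: 5 2,4-dimethoxy-6-propylbenzaldehyde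
Product: 6 2,4-dimethoxy-6-propylbenzoic acid
Conditions: NaClO2, NaH2PO4, 2-methyl-2-butene, t-BuOH/H2O, rt
Reagents that add atoms: sodium chlorite, [Na+].[O-]Cl=O
Why: Pinnick oxidation; chlorous acid oxidises the hindered aldehyde without needing attack at a crowded acyl carbon, and the alkene scavenger removes hypochlorite before it can chlorinate the electron-rich ring.

Step 5
Reactants: 6 2,4-dimethoxy-6-propylbenzoic acid; 7 2,4-dihydroxybenzaldehyde
Product: 9 4-formyl-3-hydroxyphenyl 2,4-dimethoxy-6-propylbenzoate, via 2,4-dimethoxy-6-propylbenzoyl chloride 8 (not isolated)
Conditions: (COCl)2, cat. DMF, CH2Cl2, 0 °C to rt; evaporation; then 7 (1 equiv), Et3N, cat. DMAP, CH2Cl2, 0 °C to rt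
Reagents that add atoms: oxalyl chloride, O=C(Cl)C(=O)Cl (gives the chlorine of 8; none of its atoms remains in 9)
Why: Acid chloride formation followed by DMAP-catalysed acylation of a phenol; the 4-hydroxyl of 7 is the more acidic and more nucleophilic one because the 2-hydroxyl is locked in a hydrogen bond to the formyl group, and one equivalent of the hindered chloride should stop at monoacylation.

Step 6
Reactants: 9 4-formyl-3-hydroxyphenyl 2,4-dimethoxy-6-propylbenzoate
Product: 10 3-(benzyloxy)-4-formylphenyl 2,4-dimethoxy-6-propylbenzoate
Conditions: BnBr, K2CO3, DMF, rt
Reagents that add atoms: benzyl bromide, BrCc1ccccc1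
Why: Williamson etherification of the chelated phenol; carbonate in DMF at room temperature is basic enough to alkylate a salicylaldehyde hydroxyl, and the depside ester is protected from the phenoxide by the methoxy and propyl groups flanking its carbonyl.

Step 7
Reactants: 10 3-(benzyloxy)-4-formylphenyl 2,4-dimethoxy-6-propylbenzoate
Product: 11 2-(benzyloxy)-4-[(2,4-dimethoxy-6-propylbenzoyl)oxy]benzoic acid
Conditions: NaClO2, NaH2PO4, 2-methyl-2-butene, t-BuOH/THF/H2O, rt
Reagents that add atoms: sodium chlorite, [Na+].[O-]Cl=O
Why: Pinnick oxidation; the weakly acidic buffered medium leaves the aryl ester and the benzyl ether intact and converts only the aldehyde into the acid that directs the next step.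

Step 8
Reactants: 11 2-(benzyloxy)-4-[(2,4-dimethoxy-6-propylbenzoyl)oxy]benzoic acid; 12 potassium pentyltrifluoroborate
Product: 13 2-(benzyloxy)-4-[(2,4-dimethoxy-6-propylbenzoyl)oxy]-6-pentylbenzoic acid
Conditions: 12 (3 equiv), Pd(OAc)2 (10 mol %), N-acetylglycine (20 mol %), Ag2CO3 (2 equiv), Li2CO3 (1 equiv), 1,4-benzoquinone (0.5 equiv), t-AmylOH, 90 °C; then aq. HCl
Reagents that add atoms: none
Why: The step relies on the carboxylate-directed ortho C–H alkylation of benzoic acids with alkylboron reagents under divalent palladium catalysis. The carboxylate of 11 binds divalent palladium, and a concerted metalation–deprotonation, assisted by the N-acyl amino acid ligand, cleaves C6'–H to give a five-membered palladacycle. Transmetalation from 12, activated by carbonate, places the pentyl group on palladium, and C–C reductive elimination forms the C6'–pentyl bond; coordinated benzoquinone accelerates this elimination so that it should outrun β-hydride elimination from the pentyl group. Ag2CO3 returns zerovalent palladium to divalent palladium. No ring is closed and no stereocenter is formed. The step needs site selectivity and monoalkylation, and the substrate secures both: C2' carries the benzyloxy group, so C6'–H is the only C–H ortho to the carboxylate, and ring A has no C–H ortho to its carbonyl and no free acid. The depside ester is shielded by the C2 methoxy and C6 propyl groups and should resist carbonate in a tertiary alcohol, and the benzyl ether is inert to these conditions.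

Step 9
Reactants: 13 2-(benzyloxy)-4-[(2,4-dimethoxy-6-propylbenzoyl)oxy]-6-pentylbenzoic acid
Product: 14 4-[(2,4-dimethoxy-6-propylbenzoyl)oxy]-2-hydroxy-6-pentylbenzoic acid
Conditions: H2 (1 atm), 10% Pd/C, EtOAc, rt
Reagents that add atoms: none
Why: Hydrogenolysis of an aryl benzyl ether; the conditions are neutral and at room temperature, so the aryl ester, the methyl ethers and the decarboxylation-prone salicylic acid should survive.

## Compound list

1 | 3,5-dimethoxybenzaldehyde | COc1cc(C=O)cc(OC)c1 | starting material
2 | 1,3-dimethoxy-5-(prop-1-en-1-yl)benzene (mixture of Z and E isomers) | CC=Cc1cc(OC)cc(OC)c1 | intermediate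
3 | 1,3-dimethoxy-5-propylbenzene | CCCc1cc(OC)cc(OC)c1 | intermediate
4 | N-[(2,4-dimethoxy-6-propylphenyl)methylidene]-N-methylmethanaminium chloride | CCCc1cc(OC)cc(OC)c1C=[N+](C)C.[Cl-] | intermediate
5 | 2,4-dimethoxy-6-propylbenzaldehyde | CCCc1cc(OC)cc(OC)c1C=O | intermediate
6 | 2,4-dimethoxy-6-propylbenzoic acid | CCCc1cc(OC)cc(OC)c1C(=O)O | intermediate
7 | 2,4-dihydroxybenzaldehyde | O=Cc1ccc(O)cc1O | starting material
8 | 2,4-dimethoxy-6-propylbenzoyl chloride | CCCc1cc(OC)cc(OC)c1C(=O)Cl | intermediate
9 | 4-formyl-3-hydroxyphenyl 2,4-dimethoxy-6-propylbenzoate | CCCc1cc(OC)cc(OC)c1C(=O)Oc1ccc(C=O)c(O)c1 | intermediate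
10 | 3-(benzyloxy)-4-formylphenyl 2,4-dimethoxy-6-propylbenzoate | CCCc1cc(OC)cc(OC)c1C(=O)Oc1ccc(C=O)c(OCc2ccccc2)c1 | intermediate
11 | 2-(benzyloxy)-4-[(2,4-dimethoxy-6-propylbenzoyl)oxy]benzoic acid | CCCc1cc(OC)cc(OC)c1C(=O)Oc1ccc(C(=O)O)c(OCc2ccccc2)c1 | intermediate
12 | potassium pentyltrifluoroborate | CCCCC[B-](F)(F)F.[K+] | starting material
13 | 2-(benzyloxy)-4-[(2,4-dimethoxy-6-propylbenzoyl)oxy]-6-pentylbenzoic acid | CCCCCc1cc(OC(=O)c2c(CCC)cc(OC)cc2OC)cc(OCc2ccccc2)c1C(=O)O | intermediate
14 | 4-[(2,4-dimethoxy-6-propylbenzoyl)oxy]-2-hydroxy-6-pentylbenzoic acid | CCCCCc1cc(OC(=O)c2c(CCC)cc(OC)cc2OC)cc(O)c1C(=O)O | target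

## Step count and risk

Total step count: 9. Longest linear sequence: 9 steps (1, 2, 3, 5, 6, 9, 10, 11, 13, 14); compounds 7 and 12 enter as purchased materials.

Least certain steps:

Step 8 (key step). Several processes could go wrong:
- β-hydride elimination from the pentyl–palladium intermediate before reductive elimination;
- protodeboronation of 12;
- silver- or palladium-promoted protodecarboxylation of the electron-rich, ortho-disubstituted acid at 90 °C;
- slow metalation next to a crowded carboxylate;
- cleavage of the depside ester by carbonate.

Fallback: the pentyl chain is bought with ring B instead of being installed by C–H activation. The fallback sets out from acid chloride 8 and returns at 14. Vilsmeier–Haack formylation (POCl3, DMF) of 5-pentylbenzene-1,3-diol F1 gives 2,4-dihydroxy-6-pentylbenzaldehyde F2. Its unchelated 4-hydroxyl is acylated by 8 (Et3N, cat. DMAP, CH2Cl2) to give 4-formyl-3-hydroxy-5-pentylphenyl 2,4-dimethoxy-6-propylbenzoate F3. Pinnick oxidation of F3 (NaClO2, NaH2PO4, 2-methyl-2-butene) leads directly to 14. This detour would be shorter than the main line. What the main line offers in return is independence from a pentylresorcinol building block and a chain that can be varied from the common acid 11.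

Step 5. Acyl transfer from the di-ortho-substituted chloride may be slow, and forcing it may erode the preference for the 4-hydroxyl over the 2-hydroxyl or lead to double acylation. Fallback: the mode of activation is changed from addition–elimination at a crowded acyl chloride to an acylium-type pathway. The fallback sets out from 6 and 7 and returns at 9. Acid 6 and trifluoroacetic anhydride in toluene give the mixed anhydride 2,4-dimethoxy-6-propylbenzoic trifluoroacetic anhydride F4. F4 ionises readily because of its two ortho substituents and acylates the free 4-hydroxyl of 7.

Step 6. The phenoxide of 9 or the carbonate may cleave or transfer the depside ester, and alkylation of the hydrogen-bonded hydroxyl may stall. Fallback: the benzyl ether is installed before the ester exists. The fallback sets out from 7 and returns at 10. Selective 4-O-allylation of 7 (allyl bromide, KHCO3, DMF) gives 2-hydroxy-4-(prop-2-en-1-yloxy)benzaldehyde F5. Benzylation (BnBr, K2CO3, DMF) gives 2-(benzyloxy)-4-(prop-2-en-1-yloxy)benzaldehyde F6. Deallylation (Pd(PPh3)4, morpholine, THF) gives 2-(benzyloxy)-4-hydroxybenzaldehyde F7, whose only hydroxyl is acylated by 8 (Et3N, cat. DMAP) to give 10. The same detour also removes the selectivity question of step 5.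

Step 3. Part of the formylation may go to the carbon between the two methoxy groups, and the dimethyl ether may react incompletely, which would leave an isomer that is hard to remove. Fallback: the carboxyl carbon is introduced through a halogen instead of a formyl group. The fallback sets out from 3 and returns at 6, bypassing steps 3 and 4. Bromination with NBS in MeCN at 0 °C, para to one methoxy group, gives 2-bromo-1,5-dimethoxy-3-propylbenzene F8. Bromine–lithium exchange (n-BuLi, THF, −78 °C) gives (2,4-dimethoxy-6-propylphenyl)lithium F9, which is quenched with CO2 and acidified to give 6.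

## Further compounds

F1 | step 8 | 5-pentylbenzene-1,3-diol | CCCCCc1cc(O)cc(O)c1
F2 | step 8 | 2,4-dihydroxy-6-pentylbenzaldehyde | CCCCCc1cc(O)cc(O)c1C=O
F3 | step 8 | 4-formyl-3-hydroxy-5-pentylphenyl 2,4-dimethoxy-6-propylbenzoate | CCCCCc1cc(OC(=O)c2c(CCC)cc(OC)cc2OC)cc(O)c1C=O
F4 | step 5 | 2,4-dimethoxy-6-propylbenzoic trifluoroacetic anhydride | CCCc1cc(OC)cc(OC)c1C(=O)OC(=O)C(F)(F)F
F5 | step 6 | 2-hydroxy-4-(prop-2-en-1-yloxy)benzaldehyde | C=CCOc1ccc(C=O)c(O)c1
F6 | step 6 | 2-(benzyloxy)-4-(prop-2-en-1-yloxy)benzaldehyde | C=CCOc1ccc(C=O)c(OCc2ccccc2)c1
F7 | step 6 | 2-(benzyloxy)-4-hydroxybenzaldehyde | O=Cc1ccc(O)cc1OCc1ccccc1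
F8 | step 3 | 2-bromo-1,5-dimethoxy-3-propylbenzene | CCCc1cc(OC)cc(OC)c1Br
F9 | step 3 | (2,4-dimethoxy-6-propylphenyl)lithium | [Li]c1c(CCC)cc(OC)cc1OC
A1 | alternative 1 | benzyl 2-(benzyloxy)-4-[(2,4-dihydroxy-6-propylbenzoyl)oxy]-6-pentylbenzoate | CCCCCc1cc(OC(=O)c2c(CCC)cc(O)cc2O)cc(OCc2ccccc2)c1C(=O)OCc1ccccc1
A2 | alternative 1 | 3-(benzyloxy)-4-[(benzyloxy)carbonyl]-5-pentylphenyl 3,5,7-trioxodecanoate | CCCC(=O)CC(=O)CC(=O)CC(=O)Oc1cc(CCCCC)c(C(=O)OCc2ccccc2)c(OCc2ccccc2)c1
A3 | alternative 2 | tert-butyl 4-[(2,4-dimethoxy-6-propylbenzoyl)oxy]-2-(methoxymethoxy)-6-pentylbenzoate | CCCCCc1cc(OC(=O)c2c(CCC)cc(OC)cc2OC)cc(OCOC)c1C(=O)OC(C)(C)C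
A4 | alternative 2 | [4-(tert-butoxycarbonyl)-3-(methoxymethoxy)-5-pentylphenyl]boronic acid | CCCCCc1cc(B(O)O)cc(OCOC)c1C(=O)OC(C)(C)C
A5 | alternative 3 | benzyl 4-[(2,4-dimethoxy-6-propylbenzoyl)oxy]-2-hydroxy-6-pentylbenzoate | CCCCCc1cc(OC(=O)c2c(CCC)cc(OC)cc2OC)cc(O)c1C(=O)OCc1ccccc1
A6 | alternative 3 | 2-iodo-1,5-dimethoxy-3-propylbenzene | CCCc1cc(OC)cc(OC)c1I
A7 | alternative 3 | benzyl 2,4-dihydroxy-6-pentylbenzoate | CCCCCc1cc(O)cc(O)c1C(=O)OCc1ccccc1
A8 | alternative 3 | carbon monoxide | [C-]#[O+]
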